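Late in the zeta run Q stopped moving, reading 75%, 75%, 74% and 74% from 10.0 h to 25.0 h. Zeta is the very flask in question, so I had to decide what to do with it at 40 h.

| flask | L | E | temperature | remark | time |
|---|---|---|---|---|---|
| zeta | 0.20 M | 20 µM | 40 °C | the very flask that is asked about, followed so far |  |
| gamma | 0.30 M | 20 µM | 46 °C | run made earlier |  |
| flask | 0.20 M | 20 µM | 40 °C |  | 40 h |

| run | time / h | Q / % |
|---|---|---|
| zeta | 5.00 | 31 |
| zeta | 10.0 | 75 |
| zeta | 15.0 | 75 |
| zeta | 20.0 | 74 |
| zeta | 25.0 | 74 |
| gamma | 0.250 | 3 |
| gamma | 0.833 | 3 |
| gamma | 1.33 | 9 |
| gamma | 2.50 | 20 |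
| gamma | 3.00 | 26 |

(each reading ± 1.5 percentage points)

- autumn: change nothing and wait 12 h more
- spring: at 40 h take out 90% of the Q then present, then wait 12 h
- noon: at 40 h add E, 50.0% of the amount charged, then wait 12 h

- Q that was removed still counts
- additions bring no volume worth counting

- Q, in percent of the L first charged, at 40 h
- the option that brings most further Q ("none" if no option brings more than 2 percentage points) (autumn / spring / noon / none)
- Q present, with what was taken out counted in, in percent of the L first charged, after spring
- Q present, with what was taken out counted in, in percent of the L first charged, after noon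

The mean of those late readings, 74.5%, was my answer for Q in this flask at 40 h. The decision hung on what that plateau meant, a dead catalyst or a balance. Neither zeta nor gamma tested this directly, but in zeta Q had gained 44 percentage points between 5.00 h and 10.0 h and then turned flat at a sharp corner, so I read it as a balance. From the plateau readings I took 2.92 as the standing ratio, the value of c_Q/c_L at which Q stops changing in this flask, its equilibrium constant.

Autumn leaves the ratio at that value, so I expected no gain. Noon adds E, and I took a catalyst to hasten a balance without moving it, so I expected 74.5% there too.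

Spring disturbs the ratio. It takes out 67.1% and leaves Q at 7.45% beside L at 25.5%, a ratio of 0.292, which is lower than the standing ratio. Putting that first answer back in, I let the remaining 32.9% divide again by the standing ratio. That gave Q in the flask 24.5% and, with what was taken out, 91.6%, a gain of 17 points. Provided the catalyst still worked at the pace read between 5.00 h and 10.0 h, I estimated that this would take about 1.94 h, less than the 12 h allowed. I chose spring.

The forecast, holding that “a saturated reversible reaction reaching equilibrium stops abruptly”, gave 74.5% at 40 h, spring as best, 91.6% after spring and 74.5% after noon.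

The flask gave 75.9% at 40 h, and spring was best with 16 points more, reaching 92.4%, while noon stayed at 75.9%.

    J → G (k = 1.65 × 10⁻⁶ s⁻¹, Ea = 272 kJ mol⁻¹)
    X ⇌ J + Q (K = 0.0700 M, k = 1.40 s⁻¹, Ea = 79.0 kJ mol⁻¹, ΔH = −53.0 kJ mol⁻¹)
    E → J (k = 1.99 × 10⁻⁵ s⁻¹, Ea = 94.0 kJ mol⁻¹)
    L + J ⇌ X (K = 45.0 L mol⁻¹, k = 5220 L mol⁻¹ s⁻¹, Ea = 36.0 kJ mol⁻¹, ΔH = −19.0 kJ mol⁻¹)
    (constants at 40 °C)

The choice rests on the backward step from J + Q to X. In the run with that step taken away, Q at 40 h rises from 75.9% to 100% and the best option turns, so such a run would have overturned my choice of spring. Read at 15 h, the same flask should already stand at the standing ratio, which puts Q at 74.5%; the computed value is 75.9%.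

Readings and results were generated by integration with made-up constants; scatter was added.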